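The route rests on the C9–C11 disconnection, which joins the side chain to the quaternary carbon C9 of ring B. C9 is allylic to the C1=C10 alkene of ring A, so in an enone with its carbonyl at C1 and a C9=C10 double bond it is the β-carbon. Copper-mediated 1,4-addition of the complete C11–C16 chain forms the C9–C11 bond and the quaternary stereocentre anti to the C8 methyl in one operation, and the C1–C10 enolate, trapped and converted to its triflate, fixes the later alkene position. The precursor is a tetrasubstituted bicyclic enone assembled by an asymmetric Diels–Alder reaction and an oxidative allylic transposition, together with a homoallylic bromide of defined E geometry.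

Key step: step 13

Remark: atom labels follow halimane numbering (ring A = C1–C5, C10; ring B = C5–C10; side chain C11–C16 on C9). The catalyst in step 3 is written as the (S)-form on the assumption that it directs the diene to the Cα Re face of methacrolein; should the sense prove opposite, the (R)-catalyst is used.

Step 1
Reactants: 1 2-bromocyclohex-2-en-1-one
Product: 2 6-bromo-1,4-dioxaspiro[4.5]dec-6-ene
Conditions: HOCH2CH2OH, p-TsOH (cat.), benzene, reflux, Dean–Stark
Reagents that add atoms: ethane-1,2-diol, OCCO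
Why: Acid-catalysed ketalisation with azeotropic removal of water masks the ketone carbon (the later C9) as an achiral dioxolane that tolerates the cross-coupling.

Step 2
Reactants: 2 6-bromo-1,4-dioxaspiro[4.5]dec-6-ene
Product: 3 6-ethenyl-1,4-dioxaspiro[4.5]dec-6-ene
Conditions: CH2=CHSnBu3, Pd(PPh3)4 (5 mol %), toluene, 100 °C
Reagents that add atoms: tributyl(vinyl)stannane, C=C[Sn](CCCC)(CCCC)CCCC
Why: Stille coupling of the alkenyl bromide under zerovalent palladium catalysis installs C1–C2 and gives the semicyclic diene C2=C1–C10=C5.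

Step 3
Reactants: 3 6-ethenyl-1,4-dioxaspiro[4.5]dec-6-ene; 4 methacrolein
Product: 5 (4a'S,5'S)-5'-methyl-3',4',4a',5',6',7'-hexahydro-2'H-spiro[[1,3]dioxolane-2,1'-naphthalene]-5'-carbaldehyde
Conditions: (S)-o-tolyl-CBS-oxazaborolidine·HNTf2 (20 mol %), CH2Cl2, −78 → −40 °C
Reagents that add atoms: none
Why: In this oxazaborolidinium-catalysed Diels–Alder reaction the ring-substituted diene terminus C5 should bond to the formyl-bearing carbon (ortho rule), the catalyst-bound formyl group should sit endo so that CHO ends trans to H5, and the catalyst shields one face of the s-trans enal, which sets the absolute configuration of C4 and C5.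

Step 4
Reactants: 5 (4a'S,5'S)-5'-methyl-3',4',4a',5',6',7'-hexahydro-2'H-spiro[[1,3]dioxolane-2,1'-naphthalene]-5'-carbaldehyde
Product: 7 (1S,8aR)-1-methyl-5-oxo-1,2,3,5,6,7,8,8a-octahydronaphthalene-1-carboxylic acid, via ketal acid 6 (not isolated)
Conditions: NaClO2, NaH2PO4, 2-methylbut-2-ene, t-BuOH/H2O, rt; then 2 M HCl, THF, rt
Reagents that add atoms: sodium chlorite, [Na+].[O-]Cl=O; water, O
Why: Pinnick oxidation converts the neopentyl aldehyde into the acid without touching the alkene, and acid hydrolysis of the dioxolane then frees the C9 ketone in conjugation with C1=C10; H5 is not acidified by this enone, so C5 is not at risk.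

Step 5
Reactants: 7 (1S,8aR)-1-methyl-5-oxo-1,2,3,5,6,7,8,8a-octahydronaphthalene-1-carboxylic acid
Product: 8 methyl (1S,8aR)-1-methyl-5-oxo-1,2,3,5,6,7,8,8a-octahydronaphthalene-1-carboxylate
Conditions: MeI, K2CO3, DMF, rt
Reagents that add atoms: iodomethane, CI
Why: SN2 O-alkylation of the carboxylate gives the hindered methyl ester that Fischer esterification would form only slowly.

Step 6
Reactants: 8 methyl (1S,8aR)-1-methyl-5-oxo-1,2,3,5,6,7,8,8a-octahydronaphthalene-1-carboxylate
Product: 11 methyl (1S,6R,8aR)-1,6-dimethyl-5-oxo-1,2,3,5,6,7,8,8a-octahydronaphthalene-1-carboxylate, via lithium enolate 9 (not isolated), via C8-epimeric ketone 10 (not isolated)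
Conditions: LiN(iPr)2, THF, −78 °C; MeI, −78 → −20 °C; then NaOMe (cat.), MeOH, rt
Reagents that add atoms: iodomethane, CI
Why: Kinetic α'-deprotonation of the enone at C8 and enolate alkylation install the C8 methyl, and base equilibration through the enolate should settle it equatorial, cis to H5 (8R), because ring B is anchored by the equatorial C5–C4 bond.

Step 7
Reactants: 11 methyl (1S,6R,8aR)-1,6-dimethyl-5-oxo-1,2,3,5,6,7,8,8a-octahydronaphthalene-1-carboxylate
Product: 12 methyl (1S,6R,8aR)-5-hydroxy-1,5,6-trimethyl-1,2,3,5,6,7,8,8a-octahydronaphthalene-1-carboxylate (either C5 epimer; C9 in halimane numbering)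
Conditions: MeLi, CeCl3, THF, −78 °C
Reagents that add atoms: methyllithium, [Li]C
Why: 1,2-Addition of the organocerium reagent to the enone carbonyl brings in the C9 methyl without enolising C8 or attacking the hindered ester; the configuration of the new carbinol centre is irrelevant because C9 becomes sp2 in the next step.

Step 8
Reactants: 12 methyl (1S,6R,8aR)-5-hydroxy-1,5,6-trimethyl-1,2,3,5,6,7,8,8a-octahydronaphthalene-1-carboxylate
Product: 13 methyl (1S,6R,8aR)-1,5,6-trimethyl-4-oxo-1,2,3,4,6,7,8,8a-octahydronaphthalene-1-carboxylate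
Conditions: pyridinium chlorochromate [C5H5NH][CrO3Cl], 4 Å MS, CH2Cl2, rt
Reagents that add atoms: pyridinium chlorochromate, [O-][Cr](=O)(=O)Cl.c1cc[nH+]cc1
Why: In this Babler–Dauben oxidative transposition the chromate ester of the tertiary allylic alcohol undergoes a [3,3] shift to C1 and is oxidised there, giving the C1 ketone conjugated to the new C9=C10 bond with C5 and C8 untouched.

Step 9
Reactants: 14 tert-butyl(but-3-yn-1-yloxy)dimethylsilane
Product: 17 (2E)-5-[(tert-butyldimethylsilyl)oxy]-3-methylpent-2-en-1-ol, via alkenylalane 15 (not isolated), via lithium alkenylalanate 16 (not isolated)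
Conditions: AlMe3, Cp2ZrCl2 (25 mol %), CH2Cl2, 0 °C → rt; n-BuLi, THF, −78 °C; (CH2O)n, −78 °C → rt
Reagents that add atoms: trimethylaluminium, C[Al](C)C; formaldehyde (as paraformaldehyde), C=O
Why: Negishi zirconium-catalysed carboalumination adds Me–Al syn across the terminal alkyne with Al at the terminus, and the ate complex reacts with formaldehyde with retention, which fixes the E geometry of the trisubstituted alkene.

Step 10
Reactants: 17 (2E)-5-[(tert-butyldimethylsilyl)oxy]-3-methylpent-2-en-1-ol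
Product: 18 (2E)-5-[(tert-butyldimethylsilyl)oxy]-1-[(tert-butyldiphenylsilyl)oxy]-3-methylpent-2-ene
Conditions: t-BuPh2SiCl, imidazole, DMF, rt
Reagents that add atoms: tert-butyl(chloro)diphenylsilane, CC(C)(C)[Si](Cl)(c1ccccc1)c1ccccc1
Why: Silylation of the allylic alcohol gives a robust ether that survives Grignard formation, the key step and the triflate reduction.

Step 11
Reactants: 18 (2E)-5-[(tert-butyldimethylsilyl)oxy]-1-[(tert-butyldiphenylsilyl)oxy]-3-methylpent-2-ene
Product: 19 (3E)-5-[(tert-butyldiphenylsilyl)oxy]-3-methylpent-3-en-1-ol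
Conditions: pyridinium p-toluenesulfonate, MeOH, rt
Reagents that add atoms: none
Why: Mild acid methanolysis cleaves the primary tert-butyldimethylsilyl ether selectively, the tert-butyldiphenylsilyl ether being far more stable to acid.

Step 12
Reactants: 19 (3E)-5-[(tert-butyldiphenylsilyl)oxy]-3-methylpent-3-en-1-ol
Product: 20 {[(2E)-5-bromo-3-methylpent-2-en-1-yl]oxy}(tert-butyl)diphenylsilane
Conditions: CBr4, PPh3, 2,6-lutidine, CH2Cl2, 0 °C
Reagents that add atoms: tetrabromomethane, BrC(Br)(Br)Br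
Why: Appel bromination converts the primary homoallylic alcohol into the bromide under buffered conditions that leave the silyl ether and the alkene geometry intact.

Step 13
Reactants: 13 methyl (1S,6R,8aR)-1,5,6-trimethyl-4-oxo-1,2,3,4,6,7,8,8a-octahydronaphthalene-1-carboxylate; 20 {[(2E)-5-bromo-3-methylpent-2-en-1-yl]oxy}(tert-butyl)diphenylsilane
Product: 23 methyl (1S,5S,6R,8aR)-5-{(3E)-5-[(tert-butyldiphenylsilyl)oxy]-3-methylpent-3-en-1-yl}-1,5,6-trimethyl-4-{[(trifluoromethyl)sulfonyl]oxy}-1,2,3,5,6,7,8,8a-octahydronaphthalene-1-carboxylate, via Grignard reagent 21 (not isolated), via trimethylsilyl enol ether 22 (not isolated)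
Conditions: 20, Mg, THF, rt; CuBr·SMe2 (20 mol %), 13, Me3SiCl, HMPA, THF, −78 → −40 °C; volatiles removed; CsF, PhNTf2, DME, rt
Reagents that add atoms: N-phenylbis(trifluoromethanesulfonimide), O=S(=O)(N(c1ccccc1)S(=O)(=O)C(F)(F)F)C(F)(F)F
Why: The Grignard reagent 21 and catalytic CuBr·SMe2 form a cuprate that adds to the s-cis-locked enone by π-complexation, oxidative addition at C9 and reductive elimination, Me3SiCl capturing the C1–C10 enolate as silyl enol ether 22, which CsF and PhNTf2 convert into the triflate 23 without moving the double bond. The closest known reaction type is the Me3SiCl/HMPA-accelerated copper-catalysed conjugate addition of Grignard reagents to β,β-disubstituted enones, as practised on 3,4-dimethylcyclohex-2-enone to set a vicinal cis-methyl pair, followed by fluoride-mediated triflation of a silyl enol ether. No ring is closed. The new stereocentre C9 is controlled by the C8 stereocentre: A(1,2) strain with the C9 methyl holds the C8 methyl pseudoaxial on the α face, so the cuprate should attack C9 axially from the β face, anti to it, giving 9S with the C8 and C9 methyls cis. The step needs 1,4- over 1,2-addition and over enolisation at C2 or C8, which the soft copper nucleophile and silyl activation should secure, and it needs regiospecific enolate capture, which is inherent because the enolate forms only across C1–C10.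

Step 14
Reactants: 23 methyl (1S,5S,6R,8aR)-5-{(3E)-5-[(tert-butyldiphenylsilyl)oxy]-3-methylpent-3-en-1-yl}-1,5,6-trimethyl-4-{[(trifluoromethyl)sulfonyl]oxy}-1,2,3,5,6,7,8,8a-octahydronaphthalene-1-carboxylate
Product: 24 methyl (1S,5S,6R,8aR)-5-{(3E)-5-[(tert-butyldiphenylsilyl)oxy]-3-methylpent-3-en-1-yl}-1,5,6-trimethyl-1,2,3,5,6,7,8,8a-octahydronaphthalene-1-carboxylate
Conditions: Pd(OAc)2 (5 mol %), PPh3 (10 mol %), n-Bu3N, HCO2H, DMF, 60 °C
Reagents that add atoms: none
Why: Palladium-catalysed formate reduction of the enol triflate (oxidative addition, formate decarboxylation, reductive elimination) replaces OTf by H and leaves the double bond at C1=C10; Heck closure onto the trisubstituted side-chain alkene should not compete.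

Step 15
Reactants: 24 methyl (1S,5S,6R,8aR)-5-{(3E)-5-[(tert-butyldiphenylsilyl)oxy]-3-methylpent-3-en-1-yl}-1,5,6-trimethyl-1,2,3,5,6,7,8,8a-octahydronaphthalene-1-carboxylate
Product: 25 methyl (1S,5S,6R,8aR)-5-[(3E)-5-hydroxy-3-methylpent-3-en-1-yl]-1,5,6-trimethyl-1,2,3,5,6,7,8,8a-octahydronaphthalene-1-carboxylate
Conditions: n-Bu4NF, THF, 0 °C → rt
Reagents that add atoms: none
Why: Fluoride desilylation frees the allylic alcohol; the hindered tertiary methyl ester is inert to these conditions.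

Step 16
Reactants: 25 methyl (1S,5S,6R,8aR)-5-[(3E)-5-hydroxy-3-methylpent-3-en-1-yl]-1,5,6-trimethyl-1,2,3,5,6,7,8,8a-octahydronaphthalene-1-carboxylate
Product: 26 methyl (1S,5S,6R,8aR)-5-{2-[(2R,3R)-3-(hydroxymethyl)-2-methyloxiran-2-yl]ethyl}-1,5,6-trimethyl-1,2,3,5,6,7,8,8a-octahydronaphthalene-1-carboxylate (CNP0324371.2)
Conditions: Ti(OiPr)4 (10 mol %), D-(−)-diethyl tartrate (12 mol %), t-BuOOH, 4 Å MS, CH2Cl2, −20 °C
Reagents that add atoms: tert-butyl hydroperoxide, CC(C)(C)OO
Why: Sharpless asymmetric epoxidation is directed by the allylic hydroxyl, so the ring alkene is untouched, and the D-(−)-tartrate ligand should deliver oxygen to the face of the E-alkene that gives the (13R,14R)-epoxy alcohol under reagent control.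

Compound list
1 | 2-bromocyclohex-2-en-1-one | O=C1CCCC=C1Br | starting material
2 | 6-bromo-1,4-dioxaspiro[4.5]dec-6-ene | BrC1=CCCCC12OCCO2 | intermediate
3 | 6-ethenyl-1,4-dioxaspiro[4.5]dec-6-ene | C=CC1=CCCCC12OCCO2 | intermediate
4 | methacrolein (2-methylprop-2-enal) | CC(=C)C=O | starting material
5 | (4a'S,5'S)-5'-methyl-3',4',4a',5',6',7'-hexahydro-2'H-spiro[[1,3]dioxolane-2,1'-naphthalene]-5'-carbaldehyde | O=C[C@@]1(C)CCC=C2[C@H]1CCCC23OCCO3 | intermediate
6 | (4a'R,5'S)-5'-methyl-3',4',4a',5',6',7'-hexahydro-2'H-spiro[[1,3]dioxolane-2,1'-naphthalene]-5'-carboxylic acid (ketal acid, not isolated) | OC(=O)[C@@]1(C)CCC=C2[C@H]1CCCC23OCCO3 | intermediate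
7 | (1S,8aR)-1-methyl-5-oxo-1,2,3,5,6,7,8,8a-octahydronaphthalene-1-carboxylic acid | OC(=O)[C@@]1(C)CCC=C2[C@H]1CCCC2=O | intermediate
8 | methyl (1S,8aR)-1-methyl-5-oxo-1,2,3,5,6,7,8,8a-octahydronaphthalene-1-carboxylate | COC(=O)[C@@]1(C)CCC=C2[C@H]1CCCC2=O | intermediate
9 | lithium enolate of 8 across C8–C9 (not isolated) | COC(=O)[C@@]1(C)CCC=C2[C@H]1CCC=C2O[Li] | intermediate
10 | methyl (1S,6S,8aR)-1,6-dimethyl-5-oxo-1,2,3,5,6,7,8,8a-octahydronaphthalene-1-carboxylate (C8 epimer, not isolated) | COC(=O)[C@@]1(C)CCC=C2[C@H]1CC[C@H](C)C2=O | intermediate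
11 | methyl (1S,6R,8aR)-1,6-dimethyl-5-oxo-1,2,3,5,6,7,8,8a-octahydronaphthalene-1-carboxylate | COC(=O)[C@@]1(C)CCC=C2[C@H]1CC[C@@H](C)C2=O | intermediate
12 | methyl (1S,6R,8aR)-5-hydroxy-1,5,6-trimethyl-1,2,3,5,6,7,8,8a-octahydronaphthalene-1-carboxylate (either C5 epimer) | COC(=O)[C@@]1(C)CCC=C2[C@H]1CC[C@@H](C)C2(C)O | intermediate
13 | methyl (1S,6R,8aR)-1,5,6-trimethyl-4-oxo-1,2,3,4,6,7,8,8a-octahydronaphthalene-1-carboxylate | COC(=O)[C@@]1(C)CCC(=O)C2=C(C)[C@H](C)CC[C@@H]12 | intermediate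
14 | tert-butyl(but-3-yn-1-yloxy)dimethylsilane | C#CCCO[Si](C)(C)C(C)(C)C | starting material
15 | {(1E)-4-[(tert-butyldimethylsilyl)oxy]-2-methylbut-1-en-1-yl}dimethylalane (not isolated) | C[Al](C)/C=C(\C)CCO[Si](C)(C)C(C)(C)C | intermediate
16 | lithium butyl{(1E)-4-[(tert-butyldimethylsilyl)oxy]-2-methylbut-1-en-1-yl}dimethylalanate (not isolated) | [Li+].CCCC[Al-](C)(C)/C=C(\C)CCO[Si](C)(C)C(C)(C)C | intermediate
17 | (2E)-5-[(tert-butyldimethylsilyl)oxy]-3-methylpent-2-en-1-ol | OC/C=C(\C)CCO[Si](C)(C)C(C)(C)C | intermediate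
18 | (2E)-5-[(tert-butyldimethylsilyl)oxy]-1-[(tert-butyldiphenylsilyl)oxy]-3-methylpent-2-ene | CC(C)(C)[Si](C)(C)OCC/C(C)=C/CO[Si](c1ccccc1)(c1ccccc1)C(C)(C)C | intermediate
19 | (3E)-5-[(tert-butyldiphenylsilyl)oxy]-3-methylpent-3-en-1-ol | OCC/C(C)=C/CO[Si](c1ccccc1)(c1ccccc1)C(C)(C)C | intermediate
20 | {[(2E)-5-bromo-3-methylpent-2-en-1-yl]oxy}(tert-butyl)diphenylsilane | BrCC/C(C)=C/CO[Si](c1ccccc1)(c1ccccc1)C(C)(C)C | intermediate
21 | {(3E)-5-[(tert-butyldiphenylsilyl)oxy]-3-methylpent-3-en-1-yl}magnesium bromide (not isolated) | Br[Mg]CC/C(C)=C/CO[Si](c1ccccc1)(c1ccccc1)C(C)(C)C | intermediate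
22 | methyl (1S,5S,6R,8aR)-5-{(3E)-5-[(tert-butyldiphenylsilyl)oxy]-3-methylpent-3-en-1-yl}-1,5,6-trimethyl-4-[(trimethylsilyl)oxy]-1,2,3,5,6,7,8,8a-octahydronaphthalene-1-carboxylate (not isolated) | COC(=O)[C@@]1(C)CCC(O[Si](C)(C)C)=C2[C@H]1CC[C@@H](C)[C@]2(C)CC/C(C)=C/CO[Si](c1ccccc1)(c1ccccc1)C(C)(C)C | intermediate
23 | methyl (1S,5S,6R,8aR)-5-{(3E)-5-[(tert-butyldiphenylsilyl)oxy]-3-methylpent-3-en-1-yl}-1,5,6-trimethyl-4-{[(trifluoromethyl)sulfonyl]oxy}-1,2,3,5,6,7,8,8a-octahydronaphthalene-1-carboxylate | COC(=O)[C@@]1(C)CCC(OS(=O)(=O)C(F)(F)F)=C2[C@H]1CC[C@@H](C)[C@]2(C)CC/C(C)=C/CO[Si](c1ccccc1)(c1ccccc1)C(C)(C)C | intermediate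
24 | methyl (1S,5S,6R,8aR)-5-{(3E)-5-[(tert-butyldiphenylsilyl)oxy]-3-methylpent-3-en-1-yl}-1,5,6-trimethyl-1,2,3,5,6,7,8,8a-octahydronaphthalene-1-carboxylate | COC(=O)[C@@]1(C)CCC=C2[C@H]1CC[C@@H](C)[C@]2(C)CC/C(C)=C/CO[Si](c1ccccc1)(c1ccccc1)C(C)(C)C | intermediate
25 | methyl (1S,5S,6R,8aR)-5-[(3E)-5-hydroxy-3-methylpent-3-en-1-yl]-1,5,6-trimethyl-1,2,3,5,6,7,8,8a-octahydronaphthalene-1-carboxylate | COC(=O)[C@@]1(C)CCC=C2[C@H]1CC[C@@H](C)[C@]2(C)CC/C(C)=C/CO | intermediate
26 | methyl (1S,5S,6R,8aR)-5-{2-[(2R,3R)-3-(hydroxymethyl)-2-methyloxiran-2-yl]ethyl}-1,5,6-trimethyl-1,2,3,5,6,7,8,8a-octahydronaphthalene-1-carboxylate | COC(=O)[C@@]1(C)CCC=C2[C@H]1CC[C@@H](C)[C@]2(C)CC[C@@]1(C)O[C@@H]1CO | target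

Total step count: 16. Longest linear sequence: 12 (steps 1–8, then 13–16); steps 9–12 make the side-chain bromide in a separate branch.

Steps most likely to fail

Step 13. The tetrasubstituted, peri-congested enone may react sluggishly, so that 1,2-addition, enolisation by the Grignard reagent, or attack on the α face of C9 compete. The fallback makes the C9–C11 bond by [3,3] chirality transfer. It sets out from 13: reduction with (S)-2-methyl-CBS-oxazaborolidine and BH3·SMe2 should give the 1β-allylic alcohol methyl (1S,4R,6R,8aR)-4-hydroxy-1,5,6-trimethyl-1,2,3,4,6,7,8,8a-octahydronaphthalene-1-carboxylate F1. Johnson–Claisen rearrangement with MeC(OEt)3 and catalytic propionic acid at 140 °C should deliver the acetate unit suprafacially to the β face of C9 and move the alkene to C1=C10, giving the diester methyl (1S,5S,6R,8aR)-5-(2-ethoxy-2-oxoethyl)-1,5,6-trimethyl-1,2,3,5,6,7,8,8a-octahydronaphthalene-1-carboxylate F2. LiBH4 in THF should reduce only the unhindered ethyl ester to the primary alcohol methyl (1S,5S,6R,8aR)-5-(2-hydroxyethyl)-1,5,6-trimethyl-1,2,3,5,6,7,8,8a-octahydronaphthalene-1-carboxylate F3. I2, PPh3 and imidazole give the iodide methyl (1S,5S,6R,8aR)-5-(2-iodoethyl)-1,5,6-trimethyl-1,2,3,5,6,7,8,8a-octahydronaphthalene-1-carboxylate F4. Displacement with LiC≡CH·H2NCH2CH2NH2 in DMSO gives the terminal alkyne methyl (1S,5S,6R,8aR)-5-(but-3-yn-1-yl)-1,5,6-trimethyl-1,2,3,5,6,7,8,8a-octahydronaphthalene-1-carboxylate F5. Carboalumination with AlMe3 and Cp2ZrCl2, then n-BuLi and (CH2O)n, should give 25, where the route is rejoined.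

Step 3. The cationic Lewis acid may ionise the allylic dioxolane, and endo or facial selectivity may erode with this hindered semicyclic diene. The fallback replaces catalyst control by substrate control and sets out from 1. Reduction with (S)-2-methyl-CBS-oxazaborolidine and BH3·SMe2 should give (R)-2-bromocyclohex-2-en-1-ol F6. Silylation with t-BuMe2SiCl and imidazole gives (R)-[(2-bromocyclohex-2-en-1-yl)oxy](tert-butyl)dimethylsilane F7. Stille coupling with CH2=CHSnBu3 and Pd(PPh3)4 gives the diene (R)-tert-butyl[(2-ethenylcyclohex-2-en-1-yl)oxy]dimethylsilane F8. EtAlCl2-promoted Diels–Alder reaction with methyl methacrylate, anti to the pseudoaxial silyloxy group and ester-endo, should give methyl (1S,5R,8aR)-5-[(tert-butyldimethylsilyl)oxy]-1-methyl-1,2,3,5,6,7,8,8a-octahydronaphthalene-1-carboxylate F9. n-Bu4NF gives the allylic alcohol methyl (1S,5R,8aR)-5-hydroxy-1-methyl-1,2,3,5,6,7,8,8a-octahydronaphthalene-1-carboxylate F10. Dess–Martin oxidation returns to the route at 8.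

Step 8. The tertiary allylic alcohol may dehydrate or ionise on the acidic chromium reagent, and the [3,3] shift towards the congested tetrasubstituted alkene may be slow. The fallback separates transposition from oxidation and sets out from 12. Catalytic Ph3SiOReO3 in Et2O should isomerise it to the secondary allylic alcohol methyl (1S,6R,8aR)-4-hydroxy-1,5,6-trimethyl-1,2,3,4,6,7,8,8a-octahydronaphthalene-1-carboxylate F11 (either C4 epimer). Dess–Martin periodinane then oxidises it to 13, where the route is rejoined.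

Further compounds
F1 | step 13 | methyl (1S,4R,6R,8aR)-4-hydroxy-1,5,6-trimethyl-1,2,3,4,6,7,8,8a-octahydronaphthalene-1-carboxylate | COC(=O)[C@@]1(C)CC[C@@H](O)C2=C(C)[C@H](C)CC[C@@H]12
F2 | step 13 | methyl (1S,5S,6R,8aR)-5-(2-ethoxy-2-oxoethyl)-1,5,6-trimethyl-1,2,3,5,6,7,8,8a-octahydronaphthalene-1-carboxylate | COC(=O)[C@@]1(C)CCC=C2[C@H]1CC[C@@H](C)[C@]2(C)CC(=O)OCC
F3 | step 13 | methyl (1S,5S,6R,8aR)-5-(2-hydroxyethyl)-1,5,6-trimethyl-1,2,3,5,6,7,8,8a-octahydronaphthalene-1-carboxylate | COC(=O)[C@@]1(C)CCC=C2[C@H]1CC[C@@H](C)[C@]2(C)CCO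
F4 | step 13 | methyl (1S,5S,6R,8aR)-5-(2-iodoethyl)-1,5,6-trimethyl-1,2,3,5,6,7,8,8a-octahydronaphthalene-1-carboxylate | COC(=O)[C@@]1(C)CCC=C2[C@H]1CC[C@@H](C)[C@]2(C)CCI
F5 | step 13 | methyl (1S,5S,6R,8aR)-5-(but-3-yn-1-yl)-1,5,6-trimethyl-1,2,3,5,6,7,8,8a-octahydronaphthalene-1-carboxylate | COC(=O)[C@@]1(C)CCC=C2[C@H]1CC[C@@H](C)[C@]2(C)CCC#C
F6 | step 3 | (R)-2-bromocyclohex-2-en-1-ol | O[C@@H]1CCCC=C1Br
F7 | step 3 | (R)-[(2-bromocyclohex-2-en-1-yl)oxy](tert-butyl)dimethylsilane | CC(C)(C)[Si](C)(C)O[C@@H]1CCCC=C1Br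
F8 | step 3 | (R)-tert-butyl[(2-ethenylcyclohex-2-en-1-yl)oxy]dimethylsilane | CC(C)(C)[Si](C)(C)O[C@@H]1CCCC=C1C=C
F9 | step 3 | methyl (1S,5R,8aR)-5-[(tert-butyldimethylsilyl)oxy]-1-methyl-1,2,3,5,6,7,8,8a-octahydronaphthalene-1-carboxylate | COC(=O)[C@@]1(C)CCC=C2[C@H]1CCC[C@H]2O[Si](C)(C)C(C)(C)C
F10 | step 3 | methyl (1S,5R,8aR)-5-hydroxy-1-methyl-1,2,3,5,6,7,8,8a-octahydronaphthalene-1-carboxylate | COC(=O)[C@@]1(C)CCC=C2[C@H]1CCC[C@H]2O
F11 | step 8 | methyl (1S,6R,8aR)-4-hydroxy-1,5,6-trimethyl-1,2,3,4,6,7,8,8a-octahydronaphthalene-1-carboxylate (either C4 epimer) | COC(=O)[C@@]1(C)CCC(O)C2=C(C)[C@H](C)CC[C@@H]12
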